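**Retrosynthetic overview**

- Target ⇐ convex-face hydrogenation of the 13-methylene lactone ⇐ oxidative Heck closure of ring B (C1–C12) from the pyrrole onto an α-methylbutenolide (sets C12 and C13).
- Butenolide (ring D) ⇐ ring-closing metathesis of a methacrylate ⇐ Felkin–Anh reduction of a C11 vinyl ketone (sets C11) ⇐ C11 carboxylic acid.
- C9 and C10 ⇐ Ireland–Claisen [3,3] rearrangement of the butanoate of an (R,E)-pyrrolylbutenol; the chirality comes from (R)-but-3-yn-2-ol, whose carbinol carbon later leaves as propene when ring C (azepine) is closed by metathesis.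
- Side lactone (ring E): C18 is bought as (R)-5-oxotetrahydrofuran-2-carboxylic acid, C20 is set by trans-methylation of its enolate; the pyrrole (ring A) is made by Paal–Knorr condensation on the keto aldehyde derived from that acid.
- Order of ring formation: E (bought) → A → C → D → B.

Assumption: the SMILES is read as 9S,10R,11R,12S,13S,18R,20S (numbering C1–C3, N4, C5–C9, C9a, C10–C14, side lactone C18–C21), so H9–H13 are all cis and the side lactone is trans; the four bought building blocks are taken as commercial.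

This route has not been run; conditions and selectivities are projected from analogous reactions.

**Step 1**
Reactants: 1 (R)-5-oxotetrahydrofuran-2-carboxylic acid; 2 [2-(1,3-dioxolan-2-yl)ethyl]zinc bromide
Product: 4 (R)-5-[3-(1,3-dioxolan-2-yl)propanoyl]dihydrofuran-2(3H)-one, via acid chloride 3 (not isolated)
Conditions: (COCl)2, DMF (cat.), CH2Cl2, 0 °C to rt, evaporate; then 2 (0.5 M in THF), Pd(PPh3)4 (5 mol%), THF, 0 °C to rt
Reagents that add atoms: none
Why: Negishi acylation under zerovalent palladium catalysis joins the acid chloride to the alkylzinc bromide without touching the lactone or the C18 centre, which is bought with 1.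

**Step 2**
Reactants: 4 (R)-5-[3-(1,3-dioxolan-2-yl)propanoyl]dihydrofuran-2(3H)-one; 5 but-3-en-1-amine
Product: 7 (R)-5-[1-(but-3-en-1-yl)-1H-pyrrol-2-yl]dihydrofuran-2(3H)-one, via keto aldehyde 6 (not isolated)
Conditions: AcOH–H2O (4:1), 45 °C; then 5, NaOAc, 25 °C
Reagents that add atoms: none
Why: Mild acid releases the γ-keto aldehyde, which condenses with the primary amine in a Paal–Knorr pyrrole synthesis and turns C18 into a non-enolisable pyrrolyl carbinol centre.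

**Step 3**
Reactants: 8 (R)-but-3-yn-2-ol
Product: 9 (R,E)-4-(4,4,5,5-tetramethyl-1,3,2-dioxaborolan-2-yl)but-3-en-2-ol
Conditions: B2pin2 (1.1 equiv), CuCl (5 mol%), Xantphos (6 mol%), NaOt-Bu (10 mol%), MeOH (2 equiv), THF, 25 °C
Reagents that add atoms: bis(pinacolato)diboron, CC1(C)OB(OC1(C)C)B1OC(C)(C)C(C)(C)O1
Why: Copper-catalysed syn borylation and protonation (formal hydroboration) of the terminal alkyne puts boron on the terminal carbon and gives the E-alkenylboronate with the bought carbinol centre untouched.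

**Step 4**
Reactants: 7 (R)-5-[1-(but-3-en-1-yl)-1H-pyrrol-2-yl]dihydrofuran-2(3H)-one; 9 (R,E)-4-(4,4,5,5-tetramethyl-1,3,2-dioxaborolan-2-yl)but-3-en-2-ol
Product: 11 (R)-5-{1-(but-3-en-1-yl)-5-[(R,E)-3-hydroxybut-1-en-1-yl]-1H-pyrrol-2-yl}dihydrofuran-2(3H)-one, via bromopyrrole 10 (not isolated)
Conditions: N-bromosuccinimide (1.0 equiv), THF, −78 °C; then 9 (1.3 equiv), Pd(dppf)Cl2 (5 mol%), CsF (3 equiv), THF, 55 °C
Reagents that add atoms: none
Why: Electrophilic bromination takes the only free α-position of the pyrrole, and the labile bromide is used at once in a Suzuki–Miyaura coupling that keeps the E geometry and the carbinol configuration.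

**Step 5**
Reactants: 11 (R)-5-{1-(but-3-en-1-yl)-5-[(R,E)-3-hydroxybut-1-en-1-yl]-1H-pyrrol-2-yl}dihydrofuran-2(3H)-one
Product: 12 (R,E)-4-{1-(but-3-en-1-yl)-5-[(R)-5-oxotetrahydrofuran-2-yl]-1H-pyrrol-2-yl}but-3-en-2-yl butanoate
Conditions: butanoyl chloride (1.2 equiv), Et3N, DMAP (cat.), CH2Cl2, 0 °C; used at once
Reagents that add atoms: butanoyl chloride, CCCC(Cl)=O
Why: DMAP-catalysed esterification of the secondary allylic alcohol proceeds with retention at the carbinol carbon.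

**Step 6**
Reactants: 12 (R,E)-4-{1-(but-3-en-1-yl)-5-[(R)-5-oxotetrahydrofuran-2-yl]-1H-pyrrol-2-yl}but-3-en-2-yl butanoate
Product: 14 (2R,3S,E)-3-{1-(but-3-en-1-yl)-5-[(R)-5-oxotetrahydrofuran-2-yl]-1H-pyrrol-2-yl}-2-ethylhex-4-enoic acid, via bis-silyl ketene acetal 13 (not isolated)
Conditions: LiN(i-Pr)2 (2.4 equiv), THF–DMPU (2:1), −78 °C; Me3SiCl (3 equiv), −78 to 25 °C; pH 5 citrate buffer
Reagents that add atoms: none
Why: In this Ireland–Claisen [3,3]-sigmatropic rearrangement the Z(O)-enolate (ethyl cis to O–Si) and the E-alkene react through a chair with the carbinol methyl equatorial, so the (R)-carbinol centre is transferred to C9 (S) and the syn C10 (R) centre, while the co-silylated lactone is regenerated on work-up.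

**Step 7**
Reactants: 14 (2R,3S,E)-3-{1-(but-3-en-1-yl)-5-[(R)-5-oxotetrahydrofuran-2-yl]-1H-pyrrol-2-yl}-2-ethylhex-4-enoic acid
Product: 16 (R)-2-{(9S)-3-[(R)-5-oxotetrahydrofuran-2-yl]-6,7,8,9-tetrahydro-5H-pyrrolo[1,2-a]azepin-9-yl}butanoic acid, via dihydroazepine acid 15 (not isolated)
Conditions: second-generation Grubbs catalyst (5 mol%), CH2Cl2 (3 mM), 40 °C; then 2-nitrobenzenesulfonohydrazide (6 equiv), Et3N, 25 °C
Reagents that add atoms: none
Why: Ring-closing metathesis of the N-butenyl and C9-propenyl groups closes ring C with loss of propene, and diimide reduction then saturates the new cis-alkene without double-bond migration, so C9 is preserved.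

**Step 8**
Reactants: 16 (R)-2-{(9S)-3-[(R)-5-oxotetrahydrofuran-2-yl]-6,7,8,9-tetrahydro-5H-pyrrolo[1,2-a]azepin-9-yl}butanoic acid
Product: 17 (R)-2-{(9S)-3-[(2R,4S)-4-methyl-5-oxotetrahydrofuran-2-yl]-6,7,8,9-tetrahydro-5H-pyrrolo[1,2-a]azepin-9-yl}butanoic acid
Conditions: LiN(i-Pr)2 (2.2 equiv), THF, −78 °C; MeI (1.2 equiv), −78 to −40 °C; pH 5 buffer
Reagents that add atoms: iodomethane, CI
Why: Diastereoselective enolate alkylation of the carboxylate/lactone dianion occurs on the lactone face anti to the C18 pyrrolyl group and gives the trans (18R,20S) lactone.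

**Step 9**
Reactants: 17 (R)-2-{(9S)-3-[(2R,4S)-4-methyl-5-oxotetrahydrofuran-2-yl]-6,7,8,9-tetrahydro-5H-pyrrolo[1,2-a]azepin-9-yl}butanoic acid
Product: 19 (R)-4-{(9S)-3-[(2R,4S)-4-methyl-5-oxotetrahydrofuran-2-yl]-6,7,8,9-tetrahydro-5H-pyrrolo[1,2-a]azepin-9-yl}hex-1-en-3-one, via acid chloride 18 (not isolated)
Conditions: 1-chloro-N,N,2-trimethylprop-1-en-1-amine (1.2 equiv), CH2Cl2, 0 °C to rt; then tributyl(ethenyl)stannane (1.3 equiv), Pd2(dba)3 (2.5 mol%), P(2-furyl)3 (10 mol%), THF, 50 °C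
Reagents that add atoms: tributyl(ethenyl)stannane, C=C[Sn](CCCC)(CCCC)CCCC
Why: The acid chloride is formed under neutral conditions and coupled with the vinylstannane in a Stille acylation, which gives the vinyl ketone without epimerising C10 or opening the lactone.

**Step 10**
Reactants: 19 (R)-4-{(9S)-3-[(2R,4S)-4-methyl-5-oxotetrahydrofuran-2-yl]-6,7,8,9-tetrahydro-5H-pyrrolo[1,2-a]azepin-9-yl}hex-1-en-3-one
Product: 20 (3S,4R)-4-{(9S)-3-[(2R,4S)-4-methyl-5-oxotetrahydrofuran-2-yl]-6,7,8,9-tetrahydro-5H-pyrrolo[1,2-a]azepin-9-yl}hex-1-en-3-ol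
Conditions: NaBH4 (1.2 equiv), CeCl3·7H2O (1.2 equiv), MeOH, −78 °C
Reagents that add atoms: none
Why: In this Luche 1,2-reduction hydride attacks anti to the large C9 branch (Felkin–Anh control), which gives the 11S alcohol whose oxygen will be cis to the ethyl group on ring B, the minor epimer being removed by chromatography.

**Step 11**
Reactants: 20 (3S,4R)-4-{(9S)-3-[(2R,4S)-4-methyl-5-oxotetrahydrofuran-2-yl]-6,7,8,9-tetrahydro-5H-pyrrolo[1,2-a]azepin-9-yl}hex-1-en-3-ol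
Product: 21 (3S,4R)-4-{(9S)-3-[(2R,4S)-4-methyl-5-oxotetrahydrofuran-2-yl]-6,7,8,9-tetrahydro-5H-pyrrolo[1,2-a]azepin-9-yl}hex-1-en-3-yl 2-methylprop-2-enoate
Conditions: 2-methylprop-2-enoyl chloride (1.5 equiv), Et3N, DMAP (cat.), CH2Cl2, 0 °C
Reagents that add atoms: 2-methylprop-2-enoyl chloride, CC(=C)C(Cl)=O
Why: Esterification of the allylic alcohol with retention at C11 installs C13, its methyl group and C14.

**Step 12**
Reactants: 21 (3S,4R)-4-{(9S)-3-[(2R,4S)-4-methyl-5-oxotetrahydrofuran-2-yl]-6,7,8,9-tetrahydro-5H-pyrrolo[1,2-a]azepin-9-yl}hex-1-en-3-yl 2-methylprop-2-enoate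
Product: 22 (R)-3-methyl-5-[(R)-1-{(9S)-3-[(2R,4S)-4-methyl-5-oxotetrahydrofuran-2-yl]-6,7,8,9-tetrahydro-5H-pyrrolo[1,2-a]azepin-9-yl}propyl]furan-2(5H)-one
Conditions: second-generation Hoveyda–Grubbs catalyst (10 mol%), toluene (5 mM), 80 °C
Reagents that add atoms: none
Why: Ring-closing metathesis of the methacrylate with the vinyl group gives the α-methylbutenolide (ring D) with loss of ethene, and no other alkene is left in the molecule to compete.

**Step 13**
Reactants: 22 (R)-3-methyl-5-[(R)-1-{(9S)-3-[(2R,4S)-4-methyl-5-oxotetrahydrofuran-2-yl]-6,7,8,9-tetrahydro-5H-pyrrolo[1,2-a]azepin-9-yl}propyl]furan-2(5H)-one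
Product: 23 13-methylene analogue of the target (exocyclic C13=CH2 on the cis-fused lactone; 9S,10R,11R, H12 cis to H11; side lactone 18R,20S)
Conditions: Pd(OAc)2 (1.0 equiv), NaOAc (2 equiv), DMSO–t-BuOH (1:1), 60 °C
Reagents that add atoms: none
Why: In this oxidative Heck (Fujiwara–Moritani) cyclisation Pd(OAc)2 palladates the pyrrole at C1, 6-exo syn-insertion into the butenolide and β-hydride elimination from the methyl group close ring B, and the tether on C11 allows only the cis ring fusion, which sets C12.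

**Step 14**
Reactants: 23 13-methylene analogue of the target
Product: 24 epibisdehydroneotuberostemonine J
Conditions: H2 (1 atm), RhCl(PPh3)3 (10 mol%), toluene–EtOH (1:1), 25 °C
Reagents that add atoms: none
Why: Homogeneous catalytic hydrogenation adds hydrogen to the exocyclic alkene from the convex face of the cis-fused lactone, so H13 ends up cis to H12 and H11 (13S), and it does not cleave the pyrrolyl C18–O bond.

**Compound list**

1 | (R)-5-oxotetrahydrofuran-2-carboxylic acid | OC(=O)[C@H]1CCC(=O)O1 | starting material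
2 | [2-(1,3-dioxolan-2-yl)ethyl]zinc bromide | Br[Zn]CCC1OCCO1 | starting material
3 | (R)-5-oxotetrahydrofuran-2-carbonyl chloride | ClC(=O)[C@H]1CCC(=O)O1 | intermediate
4 | (R)-5-[3-(1,3-dioxolan-2-yl)propanoyl]dihydrofuran-2(3H)-one | O=C(CCC1OCCO1)[C@H]1CCC(=O)O1 | intermediate
5 | but-3-en-1-amine | NCCC=C | starting material
6 | (R)-4-oxo-4-(5-oxotetrahydrofuran-2-yl)butanal | O=CCCC(=O)[C@H]1CCC(=O)O1 | intermediate
7 | (R)-5-[1-(but-3-en-1-yl)-1H-pyrrol-2-yl]dihydrofuran-2(3H)-one | C=CCCn1cccc1[C@H]1CCC(=O)O1 | intermediate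
8 | (R)-but-3-yn-2-ol | C[C@@H](O)C#C | starting material
9 | (R,E)-4-(4,4,5,5-tetramethyl-1,3,2-dioxaborolan-2-yl)but-3-en-2-ol | C[C@@H](O)/C=C/B1OC(C)(C)C(C)(C)O1 | intermediate
10 | (R)-5-[5-bromo-1-(but-3-en-1-yl)-1H-pyrrol-2-yl]dihydrofuran-2(3H)-one | C=CCCn1c(Br)ccc1[C@H]1CCC(=O)O1 | intermediate
11 | (R)-5-{1-(but-3-en-1-yl)-5-[(R,E)-3-hydroxybut-1-en-1-yl]-1H-pyrrol-2-yl}dihydrofuran-2(3H)-one | C[C@@H](O)/C=C/c1ccc([C@H]2CCC(=O)O2)n1CCC=C | intermediate
12 | (R,E)-4-{1-(but-3-en-1-yl)-5-[(R)-5-oxotetrahydrofuran-2-yl]-1H-pyrrol-2-yl}but-3-en-2-yl butanoate | CCCC(=O)O[C@H](C)/C=C/c1ccc([C@H]2CCC(=O)O2)n1CCC=C | intermediate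
13 | bis(trimethylsilyl) ketene acetal of 12 (ester as Z ketene acetal with ethyl cis to OSiMe3; lactone as 2-trimethylsilyloxy-4,5-dihydrofuran) | CC/C=C(\O[Si](C)(C)C)O[C@H](C)/C=C/c1ccc([C@H]2CC=C(O[Si](C)(C)C)O2)n1CCC=C | intermediate
14 | (2R,3S,E)-3-{1-(but-3-en-1-yl)-5-[(R)-5-oxotetrahydrofuran-2-yl]-1H-pyrrol-2-yl}-2-ethylhex-4-enoic acid | CC[C@@H](C(O)=O)[C@H](/C=C/C)c1ccc([C@H]2CCC(=O)O2)n1CCC=C | intermediate
15 | (R)-2-{(9S)-3-[(R)-5-oxotetrahydrofuran-2-yl]-6,9-dihydro-5H-pyrrolo[1,2-a]azepin-9-yl}butanoic acid | CC[C@@H](C(O)=O)[C@@H]1C=CCCn2c1ccc2[C@H]3CCC(=O)O3 | intermediate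
16 | (R)-2-{(9S)-3-[(R)-5-oxotetrahydrofuran-2-yl]-6,7,8,9-tetrahydro-5H-pyrrolo[1,2-a]azepin-9-yl}butanoic acid | CC[C@@H](C(O)=O)[C@@H]1CCCCn2c1ccc2[C@H]3CCC(=O)O3 | intermediate
17 | (R)-2-{(9S)-3-[(2R,4S)-4-methyl-5-oxotetrahydrofuran-2-yl]-6,7,8,9-tetrahydro-5H-pyrrolo[1,2-a]azepin-9-yl}butanoic acid | CC[C@@H](C(O)=O)[C@@H]1CCCCn2c1ccc2[C@H]3C[C@H](C)C(=O)O3 | intermediate
18 | (R)-2-{(9S)-3-[(2R,4S)-4-methyl-5-oxotetrahydrofuran-2-yl]-6,7,8,9-tetrahydro-5H-pyrrolo[1,2-a]azepin-9-yl}butanoyl chloride | CC[C@@H](C(Cl)=O)[C@@H]1CCCCn2c1ccc2[C@H]3C[C@H](C)C(=O)O3 | intermediate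
19 | (R)-4-{(9S)-3-[(2R,4S)-4-methyl-5-oxotetrahydrofuran-2-yl]-6,7,8,9-tetrahydro-5H-pyrrolo[1,2-a]azepin-9-yl}hex-1-en-3-one | CC[C@@H](C(=O)C=C)[C@@H]1CCCCn2c1ccc2[C@H]3C[C@H](C)C(=O)O3 | intermediate
20 | (3S,4R)-4-{(9S)-3-[(2R,4S)-4-methyl-5-oxotetrahydrofuran-2-yl]-6,7,8,9-tetrahydro-5H-pyrrolo[1,2-a]azepin-9-yl}hex-1-en-3-ol | CC[C@@H]([C@@H](O)C=C)[C@@H]1CCCCn2c1ccc2[C@H]3C[C@H](C)C(=O)O3 | intermediate
21 | (3S,4R)-4-{(9S)-3-[(2R,4S)-4-methyl-5-oxotetrahydrofuran-2-yl]-6,7,8,9-tetrahydro-5H-pyrrolo[1,2-a]azepin-9-yl}hex-1-en-3-yl 2-methylprop-2-enoate | CC[C@@H]([C@@H](OC(=O)C(C)=C)C=C)[C@@H]1CCCCn2c1ccc2[C@H]3C[C@H](C)C(=O)O3 | intermediate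
22 | (R)-3-methyl-5-[(R)-1-{(9S)-3-[(2R,4S)-4-methyl-5-oxotetrahydrofuran-2-yl]-6,7,8,9-tetrahydro-5H-pyrrolo[1,2-a]azepin-9-yl}propyl]furan-2(5H)-one | CC[C@@H]([C@H]4OC(=O)C(C)=C4)[C@@H]1CCCCn2c1ccc2[C@H]3C[C@H](C)C(=O)O3 | intermediate
23 | 13-methylene analogue of the target (exocyclic C13=CH2, cis-fused lactone, 9S,10R,11R,18R,20S) | CC[C@H]1[C@H]2OC(=O)C(=C)[C@H]2c2cc([C@H]3C[C@H](C)C(=O)O3)n3c2[C@H]1CCCC3 | intermediate
24 | epibisdehydroneotuberostemonine J | CC[C@H]1[C@H]2OC(=O)[C@@H](C)[C@H]2c2cc([C@H]3C[C@H](C)C(=O)O3)n3c2[C@H]1CCCC3 | target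

**Step count and risks**

Total step count: 14. Longest linear sequence: 13 (steps 1, 2 and 4 to 14, starting from 1); step 3 is a one-step side branch from 8.

The three steps most likely to fail are 13, 6 and 10.

Step 13 (oxidative Heck closure of ring B) has the least precedent: an electron-rich trialkylpyrrole may be oxidised by Pd(OAc)2, and insertion into a trisubstituted butenolide is slow. The fallback sets out from 22 and comes back to the route at 24, skipping step 14. It is an intramolecular Friedel–Crafts conjugate addition of pyrrole C1 to the butenolide, promoted by Sc(OTf)3 (10 mol%) in (CF3)2CHOH at 0 °C. The cis ring fusion is again forced by the tether, and the lactone enol is protonated on the convex face, which gives the 13S methyl directly. No new compound is made. The acid-labile pyrrolyl C18–O bond must be watched for epimerisation.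

Step 6 (Ireland–Claisen) can suffer from ionisation of the pyrrole-conjugated allylic ester 12 and from incomplete Z(O)-enolate selectivity in THF–DMPU. The fallback sets out from 7 and comes back at 14, and it pairs a Z-alkene with the intrinsically favoured E(O)-enolate.
- Bromide 10 is made as in step 4 and coupled (PdCl2(PPh3)2, CuI, i-Pr2NH) with bought (S)-but-3-yn-2-ol in a Sonogashira reaction to give (R)-5-{1-(but-3-en-1-yl)-5-[(S)-3-hydroxybut-1-yn-1-yl]-1H-pyrrol-2-yl}dihydrofuran-2(3H)-one F1.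
- Semihydrogenation (H2, Pd/CaCO3 poisoned with Pb(OAc)2, quinoline) gives (R)-5-{1-(but-3-en-1-yl)-5-[(S,Z)-3-hydroxybut-1-en-1-yl]-1H-pyrrol-2-yl}dihydrofuran-2(3H)-one F2.
- Butanoylation gives (S,Z)-4-{1-(but-3-en-1-yl)-5-[(R)-5-oxotetrahydrofuran-2-yl]-1H-pyrrol-2-yl}but-3-en-2-yl butanoate F3.
- LiN(i-Pr)2 in THF without DMPU, then Me3SiCl, gives the bis-silyl ketene acetal with ethyl trans to O–Si F4. Its chair rearrangement (S-carbinol, Z-alkene) gives the same (2R,3S) acid 14.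
- The twisted Z-vinylpyrrole ester should also be less prone to ionisation.

Step 10 (Felkin–Anh reduction) may give a low diastereomer ratio at C11. The fallback sets out from 17 and comes back at 21, and it sets C11 by addition followed by inversion.
- Acid chloride 18 is reduced (Bu3SnH, Pd(PPh3)4) to (R)-2-{(9S)-3-[(2R,4S)-4-methyl-5-oxotetrahydrofuran-2-yl]-6,7,8,9-tetrahydro-5H-pyrrolo[1,2-a]azepin-9-yl}butanal F5.
- Felkin–Anh addition of Zn(CH=CH2)2 gives the epimeric alcohol (3R,4R)-4-{(9S)-3-[(2R,4S)-4-methyl-5-oxotetrahydrofuran-2-yl]-6,7,8,9-tetrahydro-5H-pyrrolo[1,2-a]azepin-9-yl}hex-1-en-3-ol F6.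
- Mitsunobu esterification with 2-methylprop-2-enoic acid (PPh3, diisopropyl azodicarboxylate) inverts C11 and gives 21.
- The same Mitsunobu reaction also recycles the minor epimer from step 10.

**Further compounds**

F1 | step 6 | (R)-5-{1-(but-3-en-1-yl)-5-[(S)-3-hydroxybut-1-yn-1-yl]-1H-pyrrol-2-yl}dihydrofuran-2(3H)-one | C[C@H](O)C#Cc1ccc([C@H]2CCC(=O)O2)n1CCC=C
F2 | step 6 | (R)-5-{1-(but-3-en-1-yl)-5-[(S,Z)-3-hydroxybut-1-en-1-yl]-1H-pyrrol-2-yl}dihydrofuran-2(3H)-one | C[C@H](O)/C=C\c1ccc([C@H]2CCC(=O)O2)n1CCC=C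
F3 | step 6 | (S,Z)-4-{1-(but-3-en-1-yl)-5-[(R)-5-oxotetrahydrofuran-2-yl]-1H-pyrrol-2-yl}but-3-en-2-yl butanoate | CCCC(=O)O[C@@H](C)/C=C\c1ccc([C@H]2CCC(=O)O2)n1CCC=C
F4 | step 6 | bis(trimethylsilyl) ketene acetal of F3 (ethyl trans to OSiMe3) | CC/C=C(/O[Si](C)(C)C)O[C@@H](C)/C=C\c1ccc([C@H]2CC=C(O[Si](C)(C)C)O2)n1CCC=C
F5 | step 10 | (R)-2-{(9S)-3-[(2R,4S)-4-methyl-5-oxotetrahydrofuran-2-yl]-6,7,8,9-tetrahydro-5H-pyrrolo[1,2-a]azepin-9-yl}butanal | CC[C@@H](C=O)[C@@H]1CCCCn2c1ccc2[C@H]3C[C@H](C)C(=O)O3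
F6 | step 10 | (3R,4R)-4-{(9S)-3-[(2R,4S)-4-methyl-5-oxotetrahydrofuran-2-yl]-6,7,8,9-tetrahydro-5H-pyrrolo[1,2-a]azepin-9-yl}hex-1-en-3-ol | CC[C@@H]([C@H](O)C=C)[C@@H]1CCCCn2c1ccc2[C@H]3C[C@H](C)C(=O)O3
F0 | step 13 | none | none
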